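## Structural features

The target is a pentacyclic C20 diacid. Cyclohexane ring A (C1–C5, C10) is trans-fused to cyclopentane ring B (C5, C6, C8, C9, C10), which is cis-fused to cyclohexane ring C (C8, C9, C11–C14). Ring D (C8, C13–C16, with the C16=C17 methylene) spans C8 and C13, so rings C and D form a bicyclo[3.2.1]octane. A δ-lactone C10–C20(=O)–O–C12 bridges ring C a second time and puts C20, C11 and C14 on the same (α) face of ring B. There are ten stereocentres (C2, C3, C4, C5, C6, C8, C9, C10, C12, C13), most of them contiguous. Three are quaternary (C4, C8, C10), and C4 and C10 flank C5 with their carboxyl carbons C19 and C20 syn-axial on ring A. Fragile points are the exocyclic alkene (acid), the lactone (base), the epimerisable C6–H next to the C7 carboxyl, and the C3–OH/C19 β-hydroxy acid unit (retro-aldol in strong base). The real difficulty is the trans A/B fusion between two quaternary carbons combined with a ring C that sits on the hindered C20 face, plus the quaternary bridgehead C8. The key step uses the lactone-locked chair of ring C: C10 and O12 are diaxial on the α face, and on the β face the C13 substituent and H-8 are 1,3-diaxial, so a carbenoid carbon C15 on a C16 acyl group at C13 is held over the tertiary C8–H bond.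

## Logic of the disconnections

**29 ⇒ 28 ⇒ 27 (no skeletal bond).** The two acids are masked as methyl esters and the diol as an isopropylidene acetal, so that no O–H bond can intercept a carbenoid. The forward unmasking must spare the lactone and the exocyclic alkene.

**C16=C17, 27 ⇒ 26.** The alkene is cut back to the C16 ketone, because a ketone at C16 is what ring D closure leaves behind. The acid-sensitive alkene then exists only in the last three compounds. The forward step must methylenate a hindered ketone without disturbing C6.

**C8–C15, 26 ⇒ 25 (key cut).** Cutting here removes ring D, the quaternary C8 and the bicyclo[3.2.1]octane in one stroke and leaves a C–H bond at C8. The forward step must insert into C8–H with retention and must not touch the other axial hydrogen at C11.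

**C15–C16 and the oxidation level of C16, 25 ⇒ 22 + 23 ⇒ 20 ⇒ 19.** C15 comes from 23, and C16 is carried as a silyl-protected CH2OH. C13 therefore never carries an enolisable carbonyl until the cage has fixed it in the axial position. The forward oxidation and activation must not epimerise C13.

**C2–O and C3–O, 19 ⇒ 18 ⇒ 17, and the C3 carbonyl, 17 ⇒ 16 ⇒ 15.** The diol is cut to a 2-ene whose α face is shielded by the axial C19 and C20 groups. The alkene is traced to the C3 ketone, which can enolise only toward C2. The forward demand is β-face dihydroxylation.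

**C4–C18 and C5–H, 15 ⇒ 14 ⇒ 13.** The methyl group is cut last because alkylating a C4 ester enolate puts the ester axial, syn to C20. C5–H is traced to a C4=C5 alkene. The forward hydrogen must arrive on the β face to give the trans fusion.

**Ring A bonds C4–C5 and C1–C10, 13 ⇒ 12 ⇒ 11 ⇒ 9 + 10.** Ring A is removed as the five-carbon reagent 10, which brings C1–C4 and C19. This leaves C10 as the acidic carbon of a β-keto lactone. C6=C8 is kept until C10 is quaternary, so that C6 cannot compete as a nucleophile. The forward demand is C–C bond formation on the β face of C10, which the cage enforces.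

**Ring B bond C6=C8 and lactone bond C20–O12, 9 ⇒ 7; then 7 ⇒ 6 ⇒ 5.** These cuts open the cage to a monocyclic ring C carrying a 3-oxoglutarate chain. C12 is reduced before the C8 ketone is unmasked, so that C13 is already fixed when C9 becomes enolisable and the two centres cannot scramble.

**C9–C10, 5 ⇒ 3 + 4.** The ring C/chain bond is cut to a Michael acceptor and the five-carbon donor 4, which brings C5, C6, C7, C10 and C20. The forward step must set C9 by catalyst control.

**C13–C16, 3 ⇒ 2 ⇒ 1.** C16 is attached at the only enolisable position of 1, which settles the regiochemistry of the later C13 acyl group at the outset.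

## Other disconnections considered

**Alternative 1:** The cut is C9–C11 in ring C, made at the start on a fragment that holds only rings B and C. Forward, L-proline would desymmetrise the prochiral precursor of A1 by enamine aldol condensation of C11 onto one of two enantiotopic ring carbonyls (C9). This gives the (R)-enedione A1, in which C8 is already quaternary and carries C15–C17 as a propargyl group.
- In favour: a cheap catalytic step fixes the hardest centre of ring D first, and the alkyne later supplies C17 without a Wittig reaction or a diazo compound.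
- Against: A1 lacks C1–C4, C7 and C18–C20. C10 is a plain methylene that must become quaternary with C20 on the crowded face. The C6 ketone must be homologated to the C7 acid. Ring A must be annulated trans, and ring D still has to be closed from the alkyne onto C13.
- Comparison: structurally, A1 secures C8 early and leaves the A/B array open, whereas the chosen plan secures the A/B array and the lactone first and lets the cage deliver C8. Mechanistically, the enantiocontrol of the proline aldol is better established than that of the Michael addition used here, and this point goes to the alternative. It also avoids diazo chemistry, which is at least an equal point. In step economy the chosen plan should be shorter, because the work after A1 (ring A, two carboxyl carbons, lactone, ring D) exceeds what remains after the insertion.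

**Alternative 2:** The cuts are C5–C10 and C3–C4. Forward, a 2-silyloxy diene (C10=C1–C2=C3) carried on the preformed lactone and a tethered (Z)-enoate (C5=C4) would combine on heating in an intramolecular Diels–Alder reaction. This closes ring A and, as the tether ring, ring B, to give A2.
- In favour: two rings, both quaternary carbons C4 and C10 and the C3 oxygen arise in one step, and the tether fixes the C10 configuration.
- Against: the ring C/D bicyclooctane, the lactone and the diene must all be built first, so the ring D problem is moved, not solved. The dienophile carbon C4 is fully substituted, so forcing conditions and uncertain endo/exo and facial selectivity are to be expected. The C2 enol ether must still be reduced to the 2β-alcohol.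
- Comparison: for rings A and B this cycloaddition is clearly more step-economic than the stepwise annulation used here (about eight steps), and this point goes to the alternative. Structurally it places the risk at a late, crowded C–C bond formation. Mechanistically a thermal pericyclic step needs no metal, but the chosen plan sets each A/B centre by separate substrate-controlled steps whose sense can be argued from the cage.

**Alternative 3:** The cuts are C8–C9 and C12–C13. Forward, a cyclopentadiene tethered at C6 would add across a C9=C12 nitroalkene on C10. This closes ring B and a norbornene that holds C8 and C13–C16, giving A3. C11 must then be inserted between C9 and C12 by ring expansion.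
- In favour: the quaternary C8 is made by C–C bond formation with all five ring D carbons arriving in one piece, the nitro group activates the dienophile and marks C12 for oxygen, and ring A is already complete.
- Against: substituted cyclopentadienes equilibrate by 1,5-hydrogen shifts. The one-carbon expansion must choose the C9–C12 bond over C12–C13. The C15=C16 alkene must be oxidised regioselectively at C16. The lactone can close only after C12 has been converted.
- Comparison: in carbon economy for ring D and in avoiding a site-selective C–H functionalisation, the alternative is the equal or the better. Structurally it needs several corrective steps after the key step (nitro to carbonyl, expansion, alkene to methylene ketone), where the chosen plan needs one (methylenation). Mechanistically its selectivity rests on regiocontrol of a migration, that of the chosen plan on the difference between a tertiary and a deactivated secondary C–H bond.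

Key step: step 19

Assumptions and remarks on the chemistry:
- β denotes the face of ring B that carries H-5, H-8, H-9 and C1; α denotes the face that carries C4, C11, C14 and C20. Gibberellane numbering is used throughout.
- The stereodescriptors of 25 and 26 were compared atom by atom with those of 29. They agree (retention at C8), so both structures are used unchanged.
- The improvement to the precursor lies in how it is reached: C16 stays at the alcohol level until the cage exists, and the acid is activated without base.
- The quinine-derived primary amine is assumed to deliver 4 to the face of C9 that leads to 5. If the sense is opposite, the quinidine-derived pseudo-enantiomer is the catalyst.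
- Compound 10 is treated as a purchasable reagent and is used freshly distilled, because it polymerises on storage.

## Route

Step 1
Reactants: 1 1,4-dioxaspiro[4.5]dec-6-en-8-one
Product: 2 (±)-9-(hydroxymethyl)-1,4-dioxaspiro[4.5]dec-6-en-8-one
Conditions: LiN(iPr)2, THF, −78 °C; CH2O (from paraformaldehyde), −78 to −40 °C; aq. NH4Cl
Reagents that add atoms: formaldehyde, C=O
Why: The enone can be deprotonated only at the α' carbon (future C13), because the γ carbon is the ketal; aldol addition of the lithium enolate to formaldehyde installs C16 at the alcohol level. The new centre is racemic and is corrected in step 3.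

Step 2
Reactants: 2 (±)-9-(hydroxymethyl)-1,4-dioxaspiro[4.5]dec-6-en-8-one
Product: 3 (±)-9-{[tert-butyl(diphenyl)silyl]oxymethyl}-1,4-dioxaspiro[4.5]dec-6-en-8-one
Conditions: t-BuPh2SiCl, imidazole, DMF, 0 to 25 °C
Reagents that add atoms: tert-butyl(chloro)diphenylsilane, CC(C)(C)[Si](Cl)(c1ccccc1)c1ccccc1
Why: Silyl ether formation blocks retro-aldol cleavage and dehydration of the β-hydroxy ketone; this silyl group should survive the later acid, base and hydrogenation steps.

Step 3
Reactants: 3 (±)-9-{[tert-butyl(diphenyl)silyl]oxymethyl}-1,4-dioxaspiro[4.5]dec-6-en-8-one; 4 dimethyl 3-oxopentanedioate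
Product: 5 dimethyl 2-[(6S,9R)-9-{[tert-butyl(diphenyl)silyl]oxymethyl}-8-oxo-1,4-dioxaspiro[4.5]decan-6-yl]-3-oxopentanedioate (C2 of the diester chain unconfigured)
Conditions: 9-amino-9-deoxy-epi-quinine (20 mol %), CF3CO2H (40 mol %), THF, 30 °C
Reagents that add atoms: none
Why: Iminium activation of the enone by the chiral primary amine lets the 1,3-dicarbonyl add to the β carbon (organocatalytic asymmetric Michael addition), forming C9–C10 and setting C9 by catalyst control. C13, α to the ketone, should equilibrate through the enamine to the trans-2,5-diequatorial arrangement (menthone-type preference), and the minor epimer is removed at the next stage.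

Step 4
Reactants: 5 dimethyl 2-[(6S,9R)-9-{[tert-butyl(diphenyl)silyl]oxymethyl}-8-oxo-1,4-dioxaspiro[4.5]decan-6-yl]-3-oxopentanedioate
Product: 6 dimethyl 2-[(6S,8S,9R)-9-{[tert-butyl(diphenyl)silyl]oxymethyl}-8-hydroxy-1,4-dioxaspiro[4.5]decan-6-yl]-3-oxopentanedioate (12α-alcohol, all three ring substituents equatorial)
Conditions: NaBH4, MeOH–CH2Cl2 (1:1), −78 °C
Reagents that add atoms: none
Why: The 1,3-dicarbonyl unit is masked as its enol(ate), so borohydride should reduce only the ring ketone (chemoselective hydride reduction). Axial attack on the chair with both substituents equatorial should give the equatorial alcohol, trans to C13 and cis-1,3 to the C9 chain, and C13 is frozen at this point.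

Step 5
Reactants: 6 dimethyl 2-[(6S,8S,9R)-9-{[tert-butyl(diphenyl)silyl]oxymethyl}-8-hydroxy-1,4-dioxaspiro[4.5]decan-6-yl]-3-oxopentanedioate
Product: 7 dimethyl 2-[5-hydroxy-2-oxo-4-(silyloxymethyl)cyclohexyl]-3-oxopentanedioate (ring centres as in 6; C8 ketone free)
Conditions: pyridinium p-toluenesulfonate, acetone–H2O, 45 °C
Reagents that add atoms: water, O
Why: Mild acid-catalysed ketal hydrolysis frees the C8 ketone without touching the silyl ether. C9 becomes enolisable only now, when C12 and C13 are fixed, and its equatorial configuration is also the thermodynamic one.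

Step 6
Reactants: 7 dimethyl 2-[5-hydroxy-2-oxo-4-(silyloxymethyl)cyclohexyl]-3-oxopentanedioate
Product: 9 tricyclic enone lactone (ring B: C5 ketone, C6=C8, 6-CO2Me; C20→12α-O δ-lactone; 9β-H, 10β-H, 13β-CH2OSi), via bicyclic hydroxy enone diester 8 (not isolated)
Conditions: piperidine (cat.), AcOH (cat.), PhMe, reflux, Dean–Stark; then 4-(dimethylamino)pyridine (cat.), reflux
Reagents that add atoms: none
Why: Intramolecular Knoevenagel condensation of the active methylene C6 with the C8 ketone closes ring B as the conjugated enone ester. The β-keto ester at C10 then transesterifies with the cis-1,3 hydroxyl to the bridged δ-lactone (acyl transfer). The cage locks ring C in the chair with C10, O12 and C16 axial and allows only the 10β-H epimer.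

Step 7
Reactants: 9 tricyclic enone lactone; 10 methyl 3-oxopent-4-enoate
Product: 11 C10-quaternary Michael adduct (9 carrying the 5-methoxy-3,5-dioxopentyl chain C1–C4/C19 on the β face of C10)
Conditions: Cs2CO3 (10 mol %), CH2Cl2, 0 to 25 °C, slow addition of 10
Reagents that add atoms: none
Why: The β-keto lactone is the most acidic site and adds as its enolate to the unhindered vinyl ketone (Michael addition). Because C20 is tied into the lactone and C5 into ring B, the new C10–C1 bond can form only on the exo β face, which sets the quaternary C10.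

Step 8
Reactants: 11 C10-quaternary Michael adduct
Product: 12 saturated ring B keto diester (8β-H, 6β-CO2Me, 6α-H)
Conditions: H2 (3 atm), 10% Pd/C, EtOAc, 25 °C
Reagents that add atoms: none
Why: Catalytic hydrogenation of the activated tetrasubstituted enone ester, as for 2,3-disubstituted cyclopentenone esters. A five-membered ring fused to the locked chair with axial C10 can carry C6 only equatorially, so H-8 must be axial β. C6, a β-keto ester centre, should settle as the β-ester trans to C14.

Step 9
Reactants: 12 saturated ring B keto diester
Product: 13 tetracyclic enone (ring A closed: C3 ketone, C4=C5, 4-CO2Me)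
Conditions: piperidine (cat.), AcOH (cat.), PhMe, reflux, Dean–Stark
Reagents that add atoms: none
Why: Intramolecular Knoevenagel condensation of the side-chain β-keto ester methylene C4 with the C5 ketone closes ring A (second half of a Robinson-type annulation) and gives the alkylidene β-keto ester. C6 should remain the β-ester, trans to C14.

Step 10
Reactants: 13 tetracyclic enone
Product: 14 trans-fused β-keto ester (5β-H; C4 enolisable and unconfigured)
Conditions: H2 (3 atm), 10% Pd/C, EtOAc, 25 °C
Reagents that add atoms: none
Why: Hydrogenation of the alkylidene β-keto ester should deliver hydrogen to C5 from the convex β face, because the α face of ring B is covered by C20, the lactone and ring C. The closest precedent is the trans-selective reduction of 4-carboxy hydrindenones; this sets the trans A/B fusion.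

Step 11
Reactants: 14 trans-fused β-keto ester
Product: 15 C4-quaternary keto triester (4β-methyl, 4α-CO2Me)
Conditions: MeI, K2CO3, acetone, 25 to 50 °C
Reagents that add atoms: iodomethane, CI
Why: C-Methylation of the β-keto ester enolate (alkylation of a stabilised enolate) should occur on the β face, away from the axial C20 carbonyl that is 1,3 to C4. This gives the axial 4α-ester, the usual outcome when the ester is in place before the methyl group.

Step 12
Reactants: 15 C4-quaternary keto triester
Product: 16 C3 enol triflate (C2=C3)
Conditions: KN(SiMe3)2, THF, −78 °C; PhN(SO2CF3)2, −78 to 0 °C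
Reagents that add atoms: N-phenylbis(trifluoromethanesulfonimide), O=S(=O)(N(c1ccccc1)S(=O)(=O)C(F)(F)F)C(F)(F)F
Why: Only C2 can be enolised because C4 is quaternary, so the potassium enolate is trapped regiospecifically (enol triflate formation).

Step 13
Reactants: 16 C3 enol triflate
Product: 17 2-ene (C2=C3)
Conditions: Pd(OAc)2 (5 mol %), PPh3, HCO2H, n-Bu3N, DMF, 60 °C
Reagents that add atoms: none
Why: Palladium-catalysed hydride transfer from formate reduces the vinyl triflate to the alkene (reductive cleavage of an enol triflate) and leaves esters, lactone and silyl ether alone.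

Step 14
Reactants: 17 2-ene
Product: 18 2β,3β-diol
Conditions: OsO4 (2 mol %), N-methylmorpholine N-oxide, acetone–H2O, 25 °C
Reagents that add atoms: osmium tetroxide, O=[Os](=O)(=O)=O; N-methylmorpholine N-oxide, C[N+]1([O-])CCOCC1
Why: Osmium-catalysed syn-dihydroxylation should occur on the β face, because the pseudo-axial C19 ester on allylic C4 and the axial C20 on C10 shield the α face. This sets C2 and C3.

Step 15
Reactants: 18 2β,3β-diol
Product: 19 2β,3β-acetonide
Conditions: Me2C(OMe)2, pyridinium p-toluenesulfonate, acetone, 25 °C
Reagents that add atoms: 2,2-dimethoxypropane, COC(C)(C)OC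
Why: Acid-catalysed ketal exchange converts the cis-diol into the isopropylidene acetal, removing the O–H bonds that would intercept the carbenoid.

Step 16
Reactants: 19 2β,3β-acetonide
Product: 20 C16 alcohol (13β-CH2OH)
Conditions: n-Bu4NF, AcOH, THF, 25 °C
Reagents that add atoms: none
Why: Fluoride cleaves the silyl ether (desilylation); buffering with acetic acid protects the lactone and the esters.

Step 17
Reactants: 20 C16 alcohol
Product: 22 C16 carboxylic acid (axial 13β-CO2H), via C16 aldehyde 21 (not isolated)
Conditions: TEMPO (cat.), NaOCl (cat.), NaClO2, MeCN–phosphate buffer (pH 6.7), 35 °C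
Reagents that add atoms: sodium chlorite, [Na+].[O-]Cl=O
Why: Oxoammonium-catalysed oxidation with chlorite as terminal oxidant takes the alcohol through the aldehyde to the acid in one pot near neutral pH, so the axial aldehyde should not have time to epimerise at C13.

Step 18
Reactants: 22 C16 carboxylic acid; 23 (trimethylsilyl)diazomethane
Product: 25 13β-diazoacetyl ring A/B/C lactone (8β-H; 7,19-dimethyl ester; 2β,3β-acetonide), via C16 acid chloride 24 (not isolated)
Conditions: 1-chloro-N,N,2-trimethylprop-1-en-1-amine, CH2Cl2, 0 °C; then 23, MeCN–THF, 0 to 25 °C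
Reagents that add atoms: none
Why: The chloroenamine forms the acid chloride without base, so no ketene can form and the axial C13 centre should not epimerise. Acylation of the diazoalkane carbon and loss of the silyl group as Me3SiCl then give the diazoketone (Arndt–Eistert-type acylation).

Step 19
Reactants: 25 13β-diazoacetyl ring A/B/C lactone
Product: 26 16-oxo pentacycle (ring D closed; 7,19-dimethyl ester; 2β,3β-acetonide)
Conditions: Rh2(OAc)4 (1 mol %), CH2Cl2, 40 °C, slow addition of 25
Reagents that add atoms: none
Why: Rh2(OAc)4 should decompose the diazoketone with loss of N2 to an electrophilic rhodium carbenoid at C15, which inserts into the axial C8–H bond through a concerted three-centre transition state. The closest known reaction type is the dirhodium-catalysed 1,5 C–H insertion of α-diazoketones that gives cyclopentanones, here in its transannular form that gives a bicyclo[3.2.1]octanone. Ring D closes through the five-membered array C15–C16–C13–C14–C8, which is possible only because the lactone holds the C13 acyl group and H-8 1,3-diaxial on the β face of ring C. The one new stereocentre, quaternary C8, is controlled by retention at the C–H carbon, and C13 becomes the second bridgehead. The step needs selectivity for C8–H over the other axial hydrogen at C11, over the 1,4-related C–H bonds at C12 and C14, and over carbene dimerisation. C8–H is tertiary and more electron-rich, whereas C11–H is secondary and deactivated inductively by the acyloxy-bearing C12, and four-membered ring formation is strained. Acetate ligands favour this electronically discriminating insertion, the ester and acetal masking leaves no O–H bond, and slow addition at high dilution should suppress dimerisation.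

Step 20
Reactants: 26 16-oxo pentacycle
Product: 27 16-methylene pentacycle (7,19-dimethyl ester; 2β,3β-acetonide)
Conditions: Ph3PCH3Br, KOt-Bu, THF, 0 to 50 °C
Reagents that add atoms: methyltriphenylphosphonium bromide, C[P+](c1ccccc1)(c1ccccc1)c1ccccc1.[Br-]
Why: Wittig methylenation of the C16 ketone; the non-stabilised ylide should attack the ketone far faster than the esters or the hindered lactone, and C6 already has its thermodynamic configuration.

Step 21
Reactants: 27 16-methylene pentacycle
Product: 28 16-methylene 7,19-diacid 2β,3β-acetonide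
Conditions: EtSNa, DMF, 80 °C; then aq. HCl (pH 3)
Reagents that add atoms: none
Why: The thiolate cleaves both methyl esters by SN2 attack at the methyl carbon (nucleophilic dealkylation), which is insensitive to the hindrance of the axial C19 ester and should leave the secondary lactone C–O bond intact.

Step 22
Reactants: 28 16-methylene 7,19-diacid 2β,3β-acetonide
Product: 29 CNP0212122.1 (target)
Conditions: AcOH–H2O (4:1), 45 °C
Reagents that add atoms: none
Why: Mild acid hydrolysis of the isopropylidene acetal frees the diol under conditions that should be too weak to isomerise the exocyclic alkene or open the lactone.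

## Compound list

1 | 1,4-dioxaspiro[4.5]dec-6-en-8-one | O=C1C=CC2(CC1)OCCO2 | starting material
2 | (±)-9-(hydroxymethyl)-1,4-dioxaspiro[4.5]dec-6-en-8-one | O=C1C=CC2(CC1CO)OCCO2 | intermediate
3 | (±)-9-{[tert-butyl(diphenyl)silyl]oxymethyl}-1,4-dioxaspiro[4.5]dec-6-en-8-one | O=C1C=CC2(CC1CO[Si](c3ccccc3)(c3ccccc3)C(C)(C)C)OCCO2 | intermediate
4 | dimethyl 3-oxopentanedioate | COC(=O)CC(=O)CC(=O)OC | starting material
5 | dimethyl 2-[(6S,9R)-9-(silyloxymethyl)-8-oxo-1,4-dioxaspiro[4.5]decan-6-yl]-3-oxopentanedioate (silyl = tert-butyldiphenylsilyl; chain C2 unconfigured) | COC(=O)CC(=O)C(C(=O)OC)[C@@H]1CC(=O)[C@@H](CO[Si](c2ccccc2)(c2ccccc2)C(C)(C)C)CC13OCCO3 | intermediate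
6 | (6S,8S,9R)-8-hydroxy analogue of 5 (12α-OH, all-equatorial ring) | COC(=O)CC(=O)C(C(=O)OC)[C@@H]1C[C@H](O)[C@@H](CO[Si](c2ccccc2)(c2ccccc2)C(C)(C)C)CC13OCCO3 | intermediate
7 | dimethyl 2-[5-hydroxy-2-oxo-4-(silyloxymethyl)cyclohexyl]-3-oxopentanedioate (ring centres as in 6) | COC(=O)CC(=O)C(C(=O)OC)[C@@H]1C[C@H](O)[C@@H](CO[Si](c2ccccc2)(c2ccccc2)C(C)(C)C)CC1=O | intermediate
8 | bicyclic hydroxy enone diester (rings B and C; C5 ketone, C6=C8, 12α-OH; C10 unconfigured) | COC(=O)C1=C2C[C@H](CO[Si](c4ccccc4)(c4ccccc4)C(C)(C)C)[C@@H](O)C[C@H]2C(C1=O)C(=O)OC | intermediate (not isolated)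
9 | tricyclic enone lactone (C5 ketone, C6=C8, 6-CO2Me, C20→12α-O lactone, 10β-H, 13β-CH2OSi) | COC(=O)C1=C2C[C@H](CO[Si](c4ccccc4)(c4ccccc4)C(C)(C)C)[C@@H]3C[C@H]2[C@H](C1=O)C(=O)O3 | intermediate
10 | methyl 3-oxopent-4-enoate | C=CC(=O)CC(=O)OC | starting material
11 | C10-quaternary Michael adduct (5-methoxy-3,5-dioxopentyl chain on the β face of C10) | COC(=O)C1=C2C[C@H](CO[Si](c4ccccc4)(c4ccccc4)C(C)(C)C)[C@@H]3C[C@H]2[C@](CCC(=O)CC(=O)OC)(C1=O)C(=O)O3 | intermediate
12 | saturated ring B keto diester (8β-H, 6β-CO2Me) | COC(=O)[C@@H]1[C@H]2C[C@H](CO[Si](c4ccccc4)(c4ccccc4)C(C)(C)C)[C@@H]3C[C@H]2[C@](CCC(=O)CC(=O)OC)(C1=O)C(=O)O3 | intermediate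
13 | tetracyclic enone (C3 ketone, C4=C5, 4-CO2Me) | COC(=O)C1=C2[C@H](C(=O)OC)[C@H]3C[C@H](CO[Si](c5ccccc5)(c5ccccc5)C(C)(C)C)[C@@H]4C[C@H]3[C@@]2(CCC1=O)C(=O)O4 | intermediate
14 | trans-fused β-keto ester (5β-H; C4 unconfigured) | COC(=O)C1[C@H]2[C@H](C(=O)OC)[C@H]3C[C@H](CO[Si](c5ccccc5)(c5ccccc5)C(C)(C)C)[C@@H]4C[C@H]3[C@@]2(CCC1=O)C(=O)O4 | intermediate
15 | C4-quaternary keto triester (4β-Me, 4α-CO2Me) | COC(=O)[C@@]1(C)[C@H]2[C@H](C(=O)OC)[C@H]3C[C@H](CO[Si](c5ccccc5)(c5ccccc5)C(C)(C)C)[C@@H]4C[C@H]3[C@@]2(CCC1=O)C(=O)O4 | intermediate
16 | C3 enol triflate (C2=C3) | COC(=O)[C@@]1(C)[C@H]2[C@H](C(=O)OC)[C@H]3C[C@H](CO[Si](c5ccccc5)(c5ccccc5)C(C)(C)C)[C@@H]4C[C@H]3[C@@]2(CC=C1OS(=O)(=O)C(F)(F)F)C(=O)O4 | intermediate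
17 | 2-ene | COC(=O)[C@@]1(C)[C@H]2[C@H](C(=O)OC)[C@H]3C[C@H](CO[Si](c5ccccc5)(c5ccccc5)C(C)(C)C)[C@@H]4C[C@H]3[C@@]2(CC=C1)C(=O)O4 | intermediate
18 | 2β,3β-diol | COC(=O)[C@@]1(C)[C@H]2[C@H](C(=O)OC)[C@H]3C[C@H](CO[Si](c5ccccc5)(c5ccccc5)C(C)(C)C)[C@@H]4C[C@H]3[C@@]2(C[C@H](O)[C@@H]1O)C(=O)O4 | intermediate
19 | 2β,3β-acetonide | COC(=O)[C@@]1(C)[C@H]2[C@H](C(=O)OC)[C@H]3C[C@H](CO[Si](c5ccccc5)(c5ccccc5)C(C)(C)C)[C@@H]4C[C@H]3[C@@]2(C[C@@H]6OC(C)(C)O[C@H]16)C(=O)O4 | intermediate
20 | C16 alcohol (13β-CH2OH) | COC(=O)[C@@]1(C)[C@H]2[C@H](C(=O)OC)[C@H]3C[C@H](CO)[C@@H]4C[C@H]3[C@@]2(C[C@@H]6OC(C)(C)O[C@H]16)C(=O)O4 | intermediate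
21 | C16 aldehyde | COC(=O)[C@@]1(C)[C@H]2[C@H](C(=O)OC)[C@H]3C[C@H](C=O)[C@@H]4C[C@H]3[C@@]2(C[C@@H]6OC(C)(C)O[C@H]16)C(=O)O4 | intermediate (not isolated)
22 | C16 carboxylic acid (13β-CO2H) | COC(=O)[C@@]1(C)[C@H]2[C@H](C(=O)OC)[C@H]3C[C@H](C(=O)O)[C@@H]4C[C@H]3[C@@]2(C[C@@H]6OC(C)(C)O[C@H]16)C(=O)O4 | intermediate
23 | (trimethylsilyl)diazomethane | C[Si](C)(C)C=[N+]=[N-] | starting material
24 | C16 acid chloride | COC(=O)[C@@]1(C)[C@H]2[C@H](C(=O)OC)[C@H]3C[C@H](C(=O)Cl)[C@@H]4C[C@H]3[C@@]2(C[C@@H]6OC(C)(C)O[C@H]16)C(=O)O4 | intermediate (not isolated)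
25 | 13β-diazoacetyl ring A/B/C lactone, 7,19-dimethyl ester, 2β,3β-acetonide | [N-]=[N+]=CC(=O)[C@@H](C[C@@H]23)[C@@H]1C[C@H]2[C@@]2(C[C@@H]4OC(C)(C)O[C@@H]4[C@@](C)(C(=O)OC)[C@H]2[C@@H]3C(=O)OC)C(=O)O1 | intermediate
26 | 16-oxo pentacycle, 7,19-dimethyl ester, 2β,3β-acetonide | O=C1C[C@]23C[C@H]1[C@@H]1C[C@H]2[C@@]2(C[C@@H]4OC(C)(C)O[C@@H]4[C@@](C)(C(=O)OC)[C@H]2[C@@H]3C(=O)OC)C(=O)O1 | intermediate
27 | 16-methylene pentacycle, 7,19-dimethyl ester, 2β,3β-acetonide | C=C1C[C@]23C[C@H]1[C@@H]1C[C@H]2[C@@]2(C[C@@H]4OC(C)(C)O[C@@H]4[C@@](C)(C(=O)OC)[C@H]2[C@@H]3C(=O)OC)C(=O)O1 | intermediate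
28 | 16-methylene 7,19-diacid 2β,3β-acetonide | C=C1C[C@]23C[C@H]1[C@@H]1C[C@H]2[C@@]2(C[C@@H]4OC(C)(C)O[C@@H]4[C@@](C)(C(=O)O)[C@H]2[C@@H]3C(=O)O)C(=O)O1 | intermediate
29 | CNP0212122.1 (2β,3β-dihydroxy 20→12α-lactone 7,19-diacid) | C=C1C[C@]23C[C@H]1[C@@H]1C[C@H]2[C@@]2(C[C@H](O)[C@H](O)[C@@](C)(C(=O)O)[C@H]2[C@@H]3C(=O)O)C(=O)O1 | target

## Step count and least certain steps

Total step count: 22. Longest linear sequence: 22 steps (from 1; 4, 10 and 23 are purchased).

**Step 19 (key step).** The most likely failure is loss of site selectivity. The carbenoid may insert into the other axial C–H bond at C11, or dimerise, because both axial hydrogens are within reach and C8–H is flanked by the C6 ester, which hinders it and withdraws some electron density. The fallback changes the carbenoid to the doubly stabilised type, which discriminates more strongly in favour of tertiary C–H bonds. It sets out from 22 and comes back at 26. Activation of 22 with 1,1'-carbonyldiimidazole and C-acylation of Mg(O2CCH2CO2CH2CH=CH2)2 would give the allyl β-keto ester F1. Diazo transfer with 4-acetamidobenzenesulfonyl azide and Et3N would give the α-diazo-β-keto ester F2. Rh2(OAc)4 should then close ring D to the 15-allyloxycarbonyl 16-ketone F3. Pd(PPh3)4 and morpholine remove the allyl ester with loss of CO2 and return the route to 26.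

**Step 3.** The most likely failure is sluggish addition or poor enantiofacial discrimination, because the β carbon is next to the fully substituted ketal carbon and iminium formation is slowed. The fallback replaces catalyst control by a covalently bound auxiliary. It sets out from 3 and comes back at 7. Acid-catalysed ketal exchange of 3 with threo-hydrobenzoin (whichever enantiomer shields the unwanted face) would give the chiral ketal F4. A base-mediated Michael addition of 4 (catalytic 1,8-diazabicyclo[5.4.0]undec-7-ene), directed by the neighbouring phenyl group, would give the adduct F5. NaBH4 would give the alcohol F6. The acid hydrolysis of step 5 then releases the auxiliary and delivers 7.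

**Step 4.** The most likely failure is insufficient facial selectivity of hydride delivery, together with incomplete equilibration at C13 before that centre is frozen, because both preferences rest on modest conformational energy differences. The fallback sets both centres by directed reactions. It sets out from 3 and comes back at 6. Selenenylation of the enolate of 3 (LiN(iPr)2, PhSeCl) would give the α'-phenylselanyl enone F7, which has no stereochemical issue at C13 and no second acceptor. The Michael addition of step 3 would give the adduct F8. Oxidation with H2O2 and syn-elimination would give the 13,14-enone F9. Reduction with NaBH4 and CeCl3·7H2O (Luche reduction, as with 2,5-disubstituted cyclohexenones) should give the cis-1,5 allylic alcohol F10. Hydroxyl-directed hydrogenation with [Ir(cod)(PCy3)(py)]PF6 then adds hydrogen to C13 on the face of the hydroxyl group and gives 6.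

**Step 10.** The most likely failure is hydrogen delivery to the α face, giving the cis A/B fusion, or migration of the double bond to C5=C6 with loss of the C6 configuration, because C5 carries a neighbouring ester on each face. The fallback sets C5 after C4 is quaternary, when both axial carboxyl carbons block the α face. It sets out from 13 and comes back at 17. Deconjugative C-methylation of 13 (K2CO3, MeI) would give the 4-methyl 5,6-enoate F11. The conditions of steps 12 and 13 would give the enol triflate F12 and then the diene ester F13. Conjugate reduction of the enoate with Mg in MeOH, with protonation of C5 from the β face and equilibration of C6 by the methoxide formed, followed by acidic work-up to re-close any opened lactone, would give 17.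

## Further compounds

F1 | step 19 | allyl β-keto ester (13β-C(=O)CH2CO2allyl) | COC(=O)[C@@]1(C)[C@H]2[C@H](C(=O)OC)[C@H]3C[C@H](C(=O)CC(=O)OCC=C)[C@@H]4C[C@H]3[C@@]2(C[C@@H]6OC(C)(C)O[C@H]16)C(=O)O4
F2 | step 19 | α-diazo-β-keto allyl ester | COC(=O)[C@@]1(C)[C@H]2[C@H](C(=O)OC)[C@H]3C[C@H](C(=O)C(=[N+]=[N-])C(=O)OCC=C)[C@@H]4C[C@H]3[C@@]2(C[C@@H]6OC(C)(C)O[C@H]16)C(=O)O4
F3 | step 19 | 15-allyloxycarbonyl 16-oxo pentacycle (C15 unconfigured) | O=C1C(C(=O)OCC=C)[C@]23C[C@H]1[C@@H]1C[C@H]2[C@@]2(C[C@@H]4OC(C)(C)O[C@@H]4[C@@](C)(C(=O)OC)[C@H]2[C@@H]3C(=O)OC)C(=O)O1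
F4 | step 3 | threo-hydrobenzoin ketal analogue of 3 (C13 unconfigured; structures F4–F6 do not show the hand of the auxiliary) | O=C1C=CC2(CC1CO[Si](c3ccccc3)(c3ccccc3)C(C)(C)C)OC(c3ccccc3)C(c3ccccc3)O2
F5 | step 3 | threo-hydrobenzoin ketal analogue of 5 | COC(=O)CC(=O)C(C(=O)OC)[C@@H]1CC(=O)[C@@H](CO[Si](c2ccccc2)(c2ccccc2)C(C)(C)C)CC13OC(c2ccccc2)C(c2ccccc2)O3
F6 | step 3 | threo-hydrobenzoin ketal analogue of 6 | COC(=O)CC(=O)C(C(=O)OC)[C@@H]1C[C@H](O)[C@@H](CO[Si](c2ccccc2)(c2ccccc2)C(C)(C)C)CC13OC(c2ccccc2)C(c2ccccc2)O3
F7 | step 4 | (±)-9-(phenylselanyl)-9-(silyloxymethyl)-1,4-dioxaspiro[4.5]dec-6-en-8-one | O=C1C=CC2(CC1(CO[Si](c3ccccc3)(c3ccccc3)C(C)(C)C)[Se]c3ccccc3)OCCO2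
F8 | step 4 | Michael adduct of F7 and 4 (C13 unconfigured) | COC(=O)CC(=O)C(C(=O)OC)[C@@H]1CC(=O)C(CO[Si](c2ccccc2)(c2ccccc2)C(C)(C)C)([Se]c2ccccc2)CC13OCCO3
F9 | step 4 | 13,14-enone (C12 ketone, C13=C14, 13-CH2OSi) | COC(=O)CC(=O)C(C(=O)OC)[C@@H]1CC(=O)C(CO[Si](c2ccccc2)(c2ccccc2)C(C)(C)C)=CC13OCCO3
F10 | step 4 | 12α allylic alcohol (C13=C14) | COC(=O)CC(=O)C(C(=O)OC)[C@@H]1C[C@H](O)C(CO[Si](c2ccccc2)(c2ccccc2)C(C)(C)C)=CC13OCCO3
F11 | step 10 | 4β-methyl 5,6-enoate (C3 ketone, C5=C6) | COC(=O)[C@@]1(C)C2=C(C(=O)OC)[C@H]3C[C@H](CO[Si](c5ccccc5)(c5ccccc5)C(C)(C)C)[C@@H]4C[C@H]3[C@@]2(CCC1=O)C(=O)O4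
F12 | step 10 | C3 enol triflate of F11 | COC(=O)[C@@]1(C)C2=C(C(=O)OC)[C@H]3C[C@H](CO[Si](c5ccccc5)(c5ccccc5)C(C)(C)C)[C@@H]4C[C@H]3[C@@]2(CC=C1OS(=O)(=O)C(F)(F)F)C(=O)O4
F13 | step 10 | 2,5-diene ester (C2=C3, C5=C6) | COC(=O)[C@@]1(C)C2=C(C(=O)OC)[C@H]3C[C@H](CO[Si](c5ccccc5)(c5ccccc5)C(C)(C)C)[C@@H]4C[C@H]3[C@@]2(CC=C1)C(=O)O4
A1 | alternative 1 | (R)-7a-propargyl bicyclic enedione (rings B and C) | C#CC[C@]23CCC(=O)C=C2CCC3=O
A2 | alternative 2 | pentacyclic C2 silyl enol ether with C3 methoxymethyl ether | C=C1C[C@]23C[C@H]1[C@@H]1C[C@H]2[C@@]2(C=C(O[Si](C)(C)C(C)(C)C)[C@H](OCOC)[C@@](C)(C(=O)OC)[C@H]2[C@@H]3C(=O)OC)C(=O)O1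
A3 | alternative 3 | ring A/B-fused 12-nitronorbornene | C1=C[C@]23C[C@H]1[C@H]([N+](=O)[O-])[C@H]2[C@@]2(C[C@@H]4OC(C)(C)O[C@@H]4[C@@](C)(C(=O)OC)[C@H]2[C@@H]3C(=O)OC)C(=O)OC
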